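**Plan**
- Retrosynthesis: the pyran ring of the 1H-isochromene is opened at C3=C4 and at C1–C8a in one cut, giving veratraldehyde and an aryl ketone whose α-carbon (C3) carries the O2–C1 unit; the second cut is the bond between the 2,4-dimethoxyphenyl ring and the ketone carbon.
- Feature that allows this: C1 is a formaldehyde-level CH2 held between the enol oxygen O2 and C8a, which stands para to the methoxy group at C6 of the benzo ring, and C3=C4 is the α,β-bond of an aryl ketone with C4 benzylic.
- Helper: C1 is carried as the CH2 of a carboxymethyl ether (an (aroylmethoxy)acetic acid from diglycolic anhydride); the carboxyl group fixes where the cation forms and leaves as CO2 in the key step itself.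
- Forward order: Friedel–Crafts acylation joins the 2,4-dimethoxyphenyl ring to the C3–O2–C1 chain; then, in one flask, condensation with veratraldehyde makes C3=C4 and anodic decarboxylation closes the pyran ring onto the benzo ring.
- Stereochemistry: there is no stereocentre; the Z geometry of C3=C4 that the ring demands comes from the thermodynamically controlled condensation.

Key step: step 2

Remark: the target has no stereocentre, so only the ring-fixed double-bond geometry has to be set; the route has two steps, and both are treated in the list of steps at risk.

Step 1
Reactants: 1 1,3-dimethoxybenzene; 2 diglycolic anhydride (1,4-dioxane-2,6-dione)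
Product: 3 2-[2-(2,4-dimethoxyphenyl)-2-oxoethoxy]acetic acid
Conditions: AlCl3 (2.5 equiv), CH2Cl2, 0 °C to rt; then ice, aq HCl
Reagents that add atoms: none
Why: Friedel–Crafts acylation of an arene by a cyclic anhydride (the opening move of a Haworth sequence): the AlCl3-activated anhydride should attack C4 of 1,3-dimethoxybenzene, para to one methoxy group and ortho to the other, the ring opening leaves the free carboxylic acid, and the aryl ketone formed is deactivated toward a second acylation.

Step 2
Reactants: 3 2-[2-(2,4-dimethoxyphenyl)-2-oxoethoxy]acetic acid; 4 3,4-dimethoxybenzaldehyde (veratraldehyde)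
Product: 6 (6,7-dimethoxy-1H-isochromen-3-yl)(2,4-dimethoxyphenyl)methanone, via Z-chalcone acid 5 (not isolated)
Conditions: nBu4NOH (1.5 equiv, 1 M in MeOH), MeOH, rt; then aq HBF4 (1.3 equiv), evaporation (toluene azeotrope); then CH2Cl2/(CF3)2CHOH 4:1, 3 Å MS, graphite anode, Pt cathode, undivided cell, constant current (5 mA cm-2), 2.2 F mol-1, rt
Reagents that add atoms: none
Why: Proposed new method: hydroxide condenses the only enolisable carbon of 3 (the CH2 between ketone and ether oxygen; the CH2 next to the carboxylate is not acidic) with aldehyde 4 in a Claisen–Schmidt reaction, which makes C3=C4 as the thermodynamically preferred Z-enone 5 with the dimethoxyphenyl group cis to the ether oxygen. Anodic oxidation of the partly neutralised acid should then expel CO2, and a second electron transfer from the α-oxy radical (Hofer–Moest course) leaves the cation O2=C1H2 at exactly the carbon that bore the carboxyl group; this 2-oxoniatriene (C1=O2–C3=C4–C4a=C8a) attacks C8a and loses a proton, which makes C1–C8a. The closest known reaction types are the Claisen–Schmidt condensation of ω-alkoxyacetophenones, the non-Kolbe electrolysis of alkoxy- and aryloxyacetic acids, where the same kind of cation is caught by an alcohol, and the oxa-Pictet–Spengler closure of alkoxymethyl cations onto dimethoxyarenes; their union in one flask, with the tethered arene of an enol ether as the trap, is the untested part. The pyran ring closes in the 6-endo-trig oxa-Pictet–Spengler mode (equally a 6π-electrocyclisation of the oxoniatriene followed by rearomatisation). No stereocentre arises; the Z geometry of C3=C4 is set by thermodynamic control in the condensation and is then fixed by the ring. The step needs oxidation of the carboxylate in preference to the dimethoxystyryl π-system (graphite anode, low current density, limited charge; a styryl radical cation should be quenched by the neighbouring carboxylate and end in the same cation), attack at C8a para to the C6 methoxy group in preference to the crowded carbon between side chain and methoxy group (the aroyl ring offers only a carbon meta to both its methoxy groups), and capture by carbon in preference to oxygen, which the non-nucleophilic CH2Cl2–(CF3)2CHOH medium should secure because adducts at oxygen (with the solvent alcohol, the acid or the ketone oxygen) can ionise again whereas the C–C closure cannot.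

**Compound list**
1 | 1,3-dimethoxybenzene | COc1cccc(OC)c1 | starting material
2 | diglycolic anhydride (1,4-dioxane-2,6-dione) | O=C1COCC(=O)O1 | starting material
3 | 2-[2-(2,4-dimethoxyphenyl)-2-oxoethoxy]acetic acid | COc1ccc(C(=O)COCC(=O)O)c(OC)c1 | intermediate
4 | 3,4-dimethoxybenzaldehyde (veratraldehyde) | COc1ccc(C=O)cc1OC | starting material
5 | (Z)-2-{[3-(3,4-dimethoxyphenyl)-1-(2,4-dimethoxyphenyl)-1-oxoprop-2-en-2-yl]oxy}acetic acid; present in the flask as its tetrabutylammonium salt | COc1ccc(C(=O)/C(OCC(=O)O)=C/c2ccc(OC)c(OC)c2)c(OC)c1 | intermediate
6 | (6,7-dimethoxy-1H-isochromen-3-yl)(2,4-dimethoxyphenyl)methanone | COc1ccc(C(=O)C2=Cc3cc(OC)c(OC)cc3CO2)c(OC)c1 | target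

**Step count**
Total step count: 2. Longest linear sequence: 2 steps (1 → 3 → 6).

**Steps most likely to fail** (the route has two steps; both are given, the labelled one first)

1. Step 2.
 - What may go wrong: the anode may take electrons from the dimethoxystyryl π-system, or from the product (loss of hydride at C1 toward the benzopyrylium salt), in place of the carboxylate. The cation may also be diverted to oxygen nucleophiles (the ketone oxygen, the acid, residual methanol or water), which would give acetals or set the CH2 group free as formaldehyde.
 - Fallback (known reactions; sets out from 3, returns at 6): the ring is closed at the saturated stage, where the cation sits on an alkyl ether oxygen and no styryl group is present, and the double bond is put in last.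
 - The dianion of 3 (LiN(iPr)2, 2.2 equiv, THF, −78 °C) is benzylated at the ketone α-carbon with 3,4-dimethoxybenzyl bromide to give racemic 2-{[3-(3,4-dimethoxyphenyl)-1-(2,4-dimethoxyphenyl)-1-oxopropan-2-yl]oxy}acetic acid F1.
 - Non-Kolbe electrolysis of F1 in MeOH (KOH 0.2 equiv, graphite electrodes) should give, as is usual for alkoxyacetic acids, the methoxymethyl ether 3-(3,4-dimethoxyphenyl)-1-(2,4-dimethoxyphenyl)-2-(methoxymethoxy)propan-1-one F2.
 - BF3·OEt2 in CH2Cl2 at 0 °C closes F2 by the classical oxa-Pictet–Spengler reaction of a 2-arylethyl methoxymethyl ether to racemic (6,7-dimethoxy-3,4-dihydro-1H-isochromen-3-yl)(2,4-dimethoxyphenyl)methanone F3.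
 - Enol silylation at the only α-hydrogen (Me3SiOTf, Et3N, CH2Cl2) gives [(6,7-dimethoxy-1,4-dihydro-3H-isochromen-3-ylidene)(2,4-dimethoxyphenyl)methoxy]trimethylsilane F4. Saegusa–Ito oxidation (Pd(OAc)2, MeCN, rt) then removes the benzylic hydrogen at C4 and gives 6.

2. Step 1.
 - What may go wrong: AlCl3 may remove the methyl group ortho to the new ketone through the chelate, or the acylation may stall because AlCl3 is bound by the ether and carboxylate oxygens.
 - Fallback (sets out from 1 and 2, returns at 3): the ketone is made by a Weinreb ketone synthesis in place of the electrophilic acylation.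
 - 1 is brominated para to one methoxy group (N-bromosuccinimide, MeCN, 0 °C to rt) to 1-bromo-2,4-dimethoxybenzene F5.
 - 2 is opened with MeNHOMe·HCl and pyridine in CH2Cl2 to 2-{2-[methoxy(methyl)amino]-2-oxoethoxy}acetic acid F6.
 - F5 is lithiated (BuLi, THF, −78 °C) and added to the lithium carboxylate of F6 (LiN(SiMe3)2, 1 equiv); acidic work-up gives 3.

**Further compounds**
F1 | step 2 | racemic 2-{[3-(3,4-dimethoxyphenyl)-1-(2,4-dimethoxyphenyl)-1-oxopropan-2-yl]oxy}acetic acid | COc1ccc(C(=O)C(Cc2ccc(OC)c(OC)c2)OCC(=O)O)c(OC)c1
F2 | step 2 | racemic 3-(3,4-dimethoxyphenyl)-1-(2,4-dimethoxyphenyl)-2-(methoxymethoxy)propan-1-one | COCOC(Cc1ccc(OC)c(OC)c1)C(=O)c1ccc(OC)cc1OC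
F3 | step 2 | racemic (6,7-dimethoxy-3,4-dihydro-1H-isochromen-3-yl)(2,4-dimethoxyphenyl)methanone | COc1ccc(C(=O)C2Cc3cc(OC)c(OC)cc3CO2)c(OC)c1
F4 | step 2 | [(6,7-dimethoxy-1,4-dihydro-3H-isochromen-3-ylidene)(2,4-dimethoxyphenyl)methoxy]trimethylsilane | COc1ccc(C(O[Si](C)(C)C)=C2Cc3cc(OC)c(OC)cc3CO2)c(OC)c1
F5 | step 1 | 1-bromo-2,4-dimethoxybenzene | COc1ccc(Br)c(OC)c1
F6 | step 1 | 2-{2-[methoxy(methyl)amino]-2-oxoethoxy}acetic acid | CON(C)C(=O)COCC(=O)O
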